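**Plan**

- Feature: the benzene ring carries OH at C3 and C5 and a CH2–C(=O)C19H39 arm at C1, so oxygen sits on every second carbon of ring and arm. This is the pattern of a folded 3,5,7,9-tetraoxo acid (carboxyl = chain C1, ring = chain C2–C7, side-chain ketone = chain C9) that has lost its carboxyl group.
- Cuts: (a) put a CO2H back on the ring carbon between the arm and one OH, and mask the C9 ketone as a dioxolane; (b) open the ring at C2–C7 by retro-aldol to a diketo-dioxinone; (c) cut the open chain at C6–C7, C4–C5 and C8–C9, three Claisen-type acylations.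
- Forward: icosanoic acid and Meldrum's acid give a β-keto ester, then the dioxolane, then the Weinreb amide; trimethyldioxinone and acetyl chloride give the acetonyl dioxinone; its dianion and the amide give the open chain; Et3N closes the one ring; KOH removes acetonide and carboxyl; dilute acid frees the ketone.
- Stereochemistry: the target is achiral; the only stereocentre met on the way (the carbinol carbon of the aldol intermediate) is racemic and vanishes on aromatisation.

Key step: step 6

Remark: LiN(SiMe3)2 and LiN(i-Pr)2 are taken as commercial solutions. Chain numbering (dioxinone carbonyl = C1) is used in the Why lines.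

**Step 1**
Reactants: 1 icosanoic acid; 2 Meldrum's acid (2,2-dimethyl-1,3-dioxane-4,6-dione)
Product: 4 methyl 3-oxodocosanoate, via acyl Meldrum's acid 3 (not isolated)
Conditions: DCC, DMAP, CH2Cl2, 0 °C to rt; filter, wash with cold dilute HCl, evaporate; then MeOH, reflux
Reagents that add atoms: methanol, CO
Why: Carbodiimide/DMAP activation lets the acid C-acylate Meldrum's acid, and on heating in methanol the adduct 3 fragments to acetone, CO2 and an acyl ketene that methanol traps (C-acylation of Meldrum's acid followed by acyl ketene alcoholysis, the standard route to β-keto esters), which forms the C8–C9 bond.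

**Step 2**
Reactants: 4 methyl 3-oxodocosanoate; 5 ethylene glycol
Product: 6 methyl 2-(2-nonadecyl-1,3-dioxolan-2-yl)acetate
Conditions: p-TsOH·H2O (cat.), toluene, reflux, Dean–Stark trap
Reagents that add atoms: none
Why: Acid-catalysed ketalisation with azeotropic removal of water should convert the ketone only, since the ester cannot form a dioxolane, and β-keto esters are routinely protected in this way.

**Step 3**
Reactants: 6 methyl 2-(2-nonadecyl-1,3-dioxolan-2-yl)acetate
Product: 7 N-methoxy-N-methyl-2-(2-nonadecyl-1,3-dioxolan-2-yl)acetamide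
Conditions: MeNH(OMe)·HCl, i-PrMgCl, THF, −20 to 0 °C; aq. NH4Cl
Reagents that add atoms: N,O-dimethylhydroxylamine hydrochloride, CNOC.Cl
Why: The chloromagnesium amide formed from MeNH(OMe)·HCl and i-PrMgCl is a good nucleophile but a poor base, so it should convert the ester directly into the N-methoxy-N-methylamide (Weinreb amide formation by ester aminolysis) without enolising it and opening the β-dioxolane.

**Step 4**
Reactants: 8 2,2,6-trimethyl-4H-1,3-dioxin-4-one; 9 acetyl chloride
Product: 10 2,2-dimethyl-6-(2-oxopropyl)-4H-1,3-dioxin-4-one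
Conditions: 8 (2 equiv.), LiN(SiMe3)2 (2 equiv.), THF, −78 °C; then 9 (1 equiv.), −78 °C; aq. NH4Cl
Reagents that add atoms: none
Why: LiN(SiMe3)2 deprotonates the 6-methyl group to the lithium dienolate, which acetyl chloride acylates at that exocyclic γ-carbon (vinylogous Claisen acylation), the second equivalent of dienolate taking up the more acidic proton of the product so that it is not acylated twice; this makes the C4–C5 bond.

**Step 5**
Reactants: 10 2,2-dimethyl-6-(2-oxopropyl)-4H-1,3-dioxin-4-one; 7 N-methoxy-N-methyl-2-(2-nonadecyl-1,3-dioxolan-2-yl)acetamide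
Product: 11 2,2-dimethyl-6-[5-(2-nonadecyl-1,3-dioxolan-2-yl)-2,4-dioxopentyl]-4H-1,3-dioxin-4-one
Conditions: 10 (1.5 equiv.), LiN(i-Pr)2 (3.0 equiv.), THF, −78 °C; then 7 (1.0 equiv.), −78 to −40 °C; aq. NH4Cl (pH kept above 5)
Reagents that add atoms: none
Why: Double deprotonation of 10 gives a dianion whose terminal, less stabilised carbanion is the more nucleophilic site, and it should add to the Weinreb amide to a chelated lithium adduct that collapses to the ketone only on quench (Claisen-type γ-acylation of a 1,3-dicarbonyl dianion), forming the C6–C7 bond without over-addition.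

**Step 6**
Reactants: 11 2,2-dimethyl-6-[5-(2-nonadecyl-1,3-dioxolan-2-yl)-2,4-dioxopentyl]-4H-1,3-dioxin-4-one
Product: 13 7-hydroxy-2,2-dimethyl-5-[(2-nonadecyl-1,3-dioxolan-2-yl)methyl]-4H-1,3-benzodioxin-4-one, via cyclic aldol adduct 12 (not isolated)
Conditions: Et3N (2 equiv.), CH2Cl2, rt
Reagents that add atoms: none
Why: Et3N removes a proton from the CH2 between the dioxinone and the C5 ketone to give an extended enolate that is nucleophilic at dioxinone C5 (chain C2); this carbon adds to the C7 ketone, and the β-hydroxy ketone 12 should then lose water and enolise at C5 to the phenol. The closest known reaction type is the amine-mediated aldol aromatisation of diketo-dioxinones, which are masked 3,5,7-triketo esters, to isopropylidene-protected resorcylates. The single ring closes in a 6-(enolexo)-exo-trig mode, and the C2–C7 bond is the only skeletal bond made. No stereocentre results, because the carbinol carbon of 12 forms as a racemate and becomes an aromatic carbon on dehydration. The step needs aldol closure C2 to C7 to win over Claisen attack on the carboxyl carbon, pyranone formation and an alternative aldol from C4 onto C9. The dioxinone secures this by holding the carboxyl end as a poorly electrophilic cis enol ester that folds the chain, the amine is too weak a base for Claisen chemistry, and the dioxolane removes C9 as an acceptor.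

**Step 7**
Reactants: 13 7-hydroxy-2,2-dimethyl-5-[(2-nonadecyl-1,3-dioxolan-2-yl)methyl]-4H-1,3-benzodioxin-4-one
Product: 15 5-[(2-nonadecyl-1,3-dioxolan-2-yl)methyl]benzene-1,3-diol, via resorcylic acid 14 (not isolated)
Conditions: KOH (6 M aq.), 1,4-dioxane, 120 °C, sealed tube, argon; then aq. NH4Cl to pH 7
Reagents that add atoms: none
Why: Hydroxide opens the aryl ester of the acetonide with loss of acetone, and the 2,4-dihydroxybenzoate 14, electron-rich at its carboxyl-bearing carbon through the ortho and para phenoxides, should be ipso-protonated by water and lose CO2 (ester hydrolysis followed by protodecarboxylation of a β-resorcylic acid), while the base-stable dioxolane keeps the side-chain ketone from lactonising with the carboxyl group.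

**Step 8**
Reactants: 15 5-[(2-nonadecyl-1,3-dioxolan-2-yl)methyl]benzene-1,3-diol
Product: 16 1-(3,5-dihydroxyphenyl)henicosan-2-one
Conditions: 1 M aq. HCl, THF, rt
Reagents that add atoms: water, O
Why: Dilute aqueous acid should hydrolyse the dioxolane to the ketone (acid-catalysed ketal hydrolysis), and with the carboxyl group already removed nothing remains that could cyclise onto the carbonyl.

**Compound list**

1 | icosanoic acid | CCCCCCCCCCCCCCCCCCCC(=O)O | starting material
2 | Meldrum's acid (2,2-dimethyl-1,3-dioxane-4,6-dione) | CC1(C)OC(=O)CC(=O)O1 | starting material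
3 | 5-(1-hydroxyicosylidene)-2,2-dimethyl-1,3-dioxane-4,6-dione (acyl Meldrum's acid) | CCCCCCCCCCCCCCCCCCCC(O)=C1C(=O)OC(C)(C)OC1=O | intermediate (not isolated)
4 | methyl 3-oxodocosanoate | CCCCCCCCCCCCCCCCCCCC(=O)CC(=O)OC | intermediate
5 | ethylene glycol | OCCO | starting material
6 | methyl 2-(2-nonadecyl-1,3-dioxolan-2-yl)acetate | CCCCCCCCCCCCCCCCCCCC1(CC(=O)OC)OCCO1 | intermediate
7 | N-methoxy-N-methyl-2-(2-nonadecyl-1,3-dioxolan-2-yl)acetamide | CCCCCCCCCCCCCCCCCCCC1(CC(=O)N(C)OC)OCCO1 | intermediate
8 | 2,2,6-trimethyl-4H-1,3-dioxin-4-one | CC1=CC(=O)OC(C)(C)O1 | starting material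
9 | acetyl chloride | CC(=O)Cl | starting material
10 | 2,2-dimethyl-6-(2-oxopropyl)-4H-1,3-dioxin-4-one | CC(=O)CC1=CC(=O)OC(C)(C)O1 | intermediate
11 | 2,2-dimethyl-6-[5-(2-nonadecyl-1,3-dioxolan-2-yl)-2,4-dioxopentyl]-4H-1,3-dioxin-4-one | CC1(C)OC(=O)C=C(CC(=O)CC(=O)CC2(CCCCCCCCCCCCCCCCCCC)OCCO2)O1 | intermediate
12 | 5-hydroxy-2,2-dimethyl-5-[(2-nonadecyl-1,3-dioxolan-2-yl)methyl]-5,6-dihydro-4H-1,3-benzodioxine-4,7(8H)-dione, racemic (cyclic aldol adduct) | CC1(C)OC(=O)C2=C(O1)CC(=O)CC2(O)CC1(CCCCCCCCCCCCCCCCCCC)OCCO1 | intermediate (not isolated)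
13 | 7-hydroxy-2,2-dimethyl-5-[(2-nonadecyl-1,3-dioxolan-2-yl)methyl]-4H-1,3-benzodioxin-4-one | CC1(C)OC(=O)c2c(CC3(CCCCCCCCCCCCCCCCCCC)OCCO3)cc(O)cc2O1 | intermediate
14 | 2,4-dihydroxy-6-[(2-nonadecyl-1,3-dioxolan-2-yl)methyl]benzoic acid (resorcylic acid) | OC(=O)c1c(O)cc(O)cc1CC1(CCCCCCCCCCCCCCCCCCC)OCCO1 | intermediate (not isolated)
15 | 5-[(2-nonadecyl-1,3-dioxolan-2-yl)methyl]benzene-1,3-diol | CCCCCCCCCCCCCCCCCCCC1(Cc2cc(O)cc(O)c2)OCCO1 | intermediate
16 | 1-(3,5-dihydroxyphenyl)henicosan-2-one | CCCCCCCCCCCCCCCCCCCC(=O)Cc1cc(O)cc(O)c1 | target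

**Count**

Total step count: 8. Longest linear sequence: 7 steps (steps 1, 2, 3, 5, 6, 7, 8); step 4 is a one-step branch.

**Steps most likely to fail**

Step 5. The strongly basic dianion may deprotonate the amide at its α-CH2 instead of adding to the hindered carbonyl, and the resulting enolate would open the dioxolane by β-elimination. Fallback, setting out from 7 and coming back at 11: reduce 7 with i-Bu2AlH in THF at −78 °C to 2-(2-nonadecyl-1,3-dioxolan-2-yl)acetaldehyde F1. Add F1 to the dianion of 10 (LiN(i-Pr)2, THF, −78 °C), where carbonyl addition to an aldehyde is much faster than proton transfer. This should give racemic 6-[4-hydroxy-5-(2-nonadecyl-1,3-dioxolan-2-yl)-2-oxopentyl]-2,2-dimethyl-4H-1,3-dioxin-4-one F2. Oxidise F2 with Dess–Martin periodinane (NaHCO3, CH2Cl2, rt) to the diketone 11.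

Step 6. The sequence may stall at the aldol adduct without dehydration, or the amine may instead trigger β-elimination of the dioxolane next to the C7 ketone before the ring closes. Fallback, setting out from 11 and coming back at 15: heat 11 with excess methanol in toluene at 110 °C, so that loss of acetone gives an acyl ketene that methanol traps as methyl 8-(2-nonadecyl-1,3-dioxolan-2-yl)-3,5,7-trioxooctanoate F3. Cyclise this free triketo ester by the same C2–C7 aldol with Cs2CO3 in MeOH at rt to methyl 2,4-dihydroxy-6-[(2-nonadecyl-1,3-dioxolan-2-yl)methyl]benzoate F4. Subject F4 to the conditions of step 7, which should saponify it to 14 and decarboxylate that to 15.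

Step 7. Protodecarboxylation may be incomplete in hot alkali, and acid used on work-up could then strip the ketal while the carboxyl group is still present, which leads to lactonisation onto the ketone. Fallback, setting out from 13 and coming back at 15: open the acetonide by transesterification with benzyl alcohol and Cs2CO3 at 60 °C to benzyl 2,4-dihydroxy-6-[(2-nonadecyl-1,3-dioxolan-2-yl)methyl]benzoate F5. Cleave the benzyl ester under neutral conditions (H2, Pd/C, EtOAc with a trace of Et3N) to isolate the acid 14 as its ammonium salt. Decarboxylate 14 thermally in DMF at 120 °C to 15, with the ketal never exposed to aqueous acid.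

**Further compounds**

F1 | step 5 | 2-(2-nonadecyl-1,3-dioxolan-2-yl)acetaldehyde | CCCCCCCCCCCCCCCCCCCC1(CC=O)OCCO1
F2 | step 5 | 6-[4-hydroxy-5-(2-nonadecyl-1,3-dioxolan-2-yl)-2-oxopentyl]-2,2-dimethyl-4H-1,3-dioxin-4-one (racemic) | CC1(C)OC(=O)C=C(CC(=O)CC(O)CC2(CCCCCCCCCCCCCCCCCCC)OCCO2)O1
F3 | step 6 | methyl 8-(2-nonadecyl-1,3-dioxolan-2-yl)-3,5,7-trioxooctanoate | COC(=O)CC(=O)CC(=O)CC(=O)CC1(CCCCCCCCCCCCCCCCCCC)OCCO1
F4 | step 6 | methyl 2,4-dihydroxy-6-[(2-nonadecyl-1,3-dioxolan-2-yl)methyl]benzoate | COC(=O)c1c(O)cc(O)cc1CC1(CCCCCCCCCCCCCCCCCCC)OCCO1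
F5 | step 7 | benzyl 2,4-dihydroxy-6-[(2-nonadecyl-1,3-dioxolan-2-yl)methyl]benzoate | O=C(OCc1ccccc1)c1c(O)cc(O)cc1CC1(CCCCCCCCCCCCCCCCCCC)OCCO1
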